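**Plan**
1. Retrosynthesis: the enal is traced back to a nitrile; both 1,4-dioxane rings are then opened at their aryl–oxygen bonds, O(C7)–C5 of ring A and O(C8')–C5 of ring B, giving an acyclic bis(2-bromoaryl ether) diol; next the C7–C8 bond is cut (glycolate aldol), then the O–C4 aryl ether bond of ring B (SNAr), then the ring C–C7' ketone bond.
2. Forward: ring C aryllithium + (S)-glycerate acetonide → ketone → anti carbinol → aryl ether to ring B → syn aldol with the ring A glycolyl imide → diol, tetraol, bis-silyl ether → one-flask double C–O cyclisation closing dioxane ring 1 and dioxane ring 2 → aldehyde → enal → desilylation.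
3. Stereochemistry: C8' comes from the chiral pool; C7' from a chelation-controlled ketone reduction (erythro, hence cis ring 2); C7 and C8 from an (R)-4-benzyloxazolidinone syn aldol (threo, hence trans ring 1). The key step forms only aryl–O bonds, so all four centres pass through unchanged.
4. Enabling feature: in ring A and in ring B alike, the oxygen on C4 (para to the carbon substituent) is an ether oxygen that can be set early, and the neighbouring C5 can carry bromine. Each secondary hydroxyl (on C7, on C8') can then reach only its own C5, closing a six-membered O–C–C–O–C(aryl)–C(aryl) ring once the primary hydroxyls are silylated.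

Key step: step 10

Remark: read as written, the SMILES has dioxane ring 1 trans (7S,8S) and dioxane ring 2 cis (7'R,8'S), and the route is built for exactly this isomer. Locants: ring A = enal-bearing arene, ring B = central arene, ring C = catechol, each numbered from its carbon substituent as C1; C7/C8 = aryl-bearing/CH2O-bearing carbons of dioxane ring 1 (on ring A), C7'/C8' = the same for dioxane ring 2 (on ring B).

**Step 1**
Reactants: 1 4-bromobenzene-1,2-diol
Product: 2 4-bromo-1,2-bis(triisopropylsilyloxy)benzene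
Conditions: i-Pr3SiCl (2.4 equiv), imidazole, DMF, 25 to 50 °C
Reagents that add atoms: chlorotriisopropylsilane, CC(C)[Si](Cl)(C(C)C)C(C)C
Why: Imidazole-promoted silylation of both phenols; the bulky silyl ethers should survive the aryllithium, alkoxide and carbonate steps and fall to fluoride at the end (silyl ether formation).

**Step 2**
Reactants: 2 4-bromo-1,2-bis(triisopropylsilyloxy)benzene, 3 methyl (S)-2,2-dimethyl-1,3-dioxolane-4-carboxylate
Product: 5 [3,4-bis(triisopropylsilyloxy)phenyl][(4S)-2,2-dimethyl-1,3-dioxolan-4-yl]methanone, via aryllithium 4 (not isolated)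
Conditions: n-BuLi, THF, −78 °C; then transfer into 3 (1.2 equiv), THF, −78 °C; AcOH quench at −78 °C
Reagents that add atoms: none
Why: Bromine–lithium exchange followed by acyl substitution on the α-alkoxy ester, whose chelated lithium hemiketal should resist a second addition at −78 °C; C8' is taken unchanged from the chiral pool (halogen–lithium exchange, ketone synthesis from an ester).

**Step 3**
Reactants: 5 [3,4-bis(triisopropylsilyloxy)phenyl][(4S)-2,2-dimethyl-1,3-dioxolan-4-yl]methanone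
Product: 6 (R)-[3,4-bis(triisopropylsilyloxy)phenyl][(4S)-2,2-dimethyl-1,3-dioxolan-4-yl]methanol
Conditions: Zn(BH4)2 (pre-formed ethereal solution), Et2O, −30 to 0 °C; aqueous NH4Cl
Reagents that add atoms: none
Why: Zinc should bridge the carbonyl oxygen and the adjacent dioxolane oxygen so that hydride arrives on the face flanked by the C8' hydrogen, setting C7' as R in the anti (erythro) carbinol (Cram-chelate-controlled reduction).

**Step 4**
Reactants: 6 (R)-[3,4-bis(triisopropylsilyloxy)phenyl][(4S)-2,2-dimethyl-1,3-dioxolan-4-yl]methanol, 7 3-bromo-4-fluorobenzaldehyde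
Product: 8 3-bromo-4-{(R)-[3,4-bis(triisopropylsilyloxy)phenyl][(4S)-2,2-dimethyl-1,3-dioxolan-4-yl]methoxy}benzaldehyde
Conditions: KN(SiMe3)2 (1.05 equiv), THF, −40 °C; then 7, −40 to 0 °C
Reagents that add atoms: none
Why: The potassium alkoxide should displace the fluoride para to the formyl group through a Meisenheimer adduct; C7' is retained because its C–O bond is not touched, and the meta bromide is not activated (nucleophilic aromatic substitution).

**Step 5**
Reactants: 9 3-bromo-4-hydroxybenzonitrile, 10 (R)-4-benzyl-3-(chloroacetyl)oxazolidin-2-one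
Product: 11 (R)-4-benzyl-3-[(2-bromo-4-cyanophenoxy)acetyl]oxazolidin-2-one
Conditions: K2CO3, NaI (10 mol %), acetone, 50 °C
Reagents that add atoms: none
Why: The acidic phenol is alkylated at the α-halo imide carbon under mild carbonate conditions that should leave the imide intact (Williamson ether synthesis with Finkelstein catalysis).

**Step 6**
Reactants: 11 (R)-4-benzyl-3-[(2-bromo-4-cyanophenoxy)acetyl]oxazolidin-2-one (1.3 equiv), 8 3-bromo-4-{(R)-[3,4-bis(triisopropylsilyloxy)phenyl][(4S)-2,2-dimethyl-1,3-dioxolan-4-yl]methoxy}benzaldehyde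
Product: 13 (R)-4-benzyl-3-[(2R,3S)-2-(2-bromo-4-cyanophenoxy)-3-(3-bromo-4-{(R)-[3,4-bis(triisopropylsilyloxy)phenyl][(4S)-2,2-dimethyl-1,3-dioxolan-4-yl]methoxy}phenyl)-3-hydroxypropanoyl]oxazolidin-2-one, via Z-boron enolate 12 (not isolated)
Conditions: Bu2BOTf, Et3N, CH2Cl2, −78 to 0 °C; then 8, −78 to 0 °C; pH 7 buffer, MeOH, H2O2, 0 °C
Reagents that add atoms: none
Why: The Z-dibutylboron enolate should react through a closed chair transition state in which the auxiliary's benzyl group blocks one enolate face, giving the syn adduct (2R,3S) that corresponds to threo C7 (S) and C8 (S) (Evans syn glycolate aldol).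

**Step 7**
Reactants: 13 the syn aldol imide
Product: 14 3-bromo-4-{[(1S,2S)-1-(3-bromo-4-{(R)-[3,4-bis(triisopropylsilyloxy)phenyl][(4S)-2,2-dimethyl-1,3-dioxolan-4-yl]methoxy}phenyl)-1,3-dihydroxypropan-2-yl]oxy}benzonitrile
Conditions: LiBH4, MeOH (1 equiv), THF, 0 °C
Reagents that add atoms: none
Why: LiBH4 should reduce the activated exocyclic imide carbonyl to the primary alcohol and release the auxiliary while nitrile, aryl bromides and silyl ethers are left alone (reductive auxiliary cleavage).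

**Step 8**
Reactants: 14 the 1,3-diol acetonide
Product: 15 3-bromo-4-{[(1S,2S)-1-(3-bromo-4-{[(1R,2S)-1-[3,4-bis(triisopropylsilyloxy)phenyl]-2,3-dihydroxypropyl]oxy}phenyl)-1,3-dihydroxypropan-2-yl]oxy}benzonitrile
Conditions: AcOH/H2O/THF (4:1:1), 40 °C
Reagents that add atoms: none
Why: Mild aqueous acid should hydrolyse the terminal isopropylidene acetal while the aryl silyl ethers and both aryl ethers are stable (acetal hydrolysis).

**Step 9**
Reactants: 15 the tetraol
Product: 16 3-bromo-4-{[(1S,2S)-1-(3-bromo-4-{[(1R,2S)-1-[3,4-bis(triisopropylsilyloxy)phenyl]-3-(tert-butyldimethylsilyloxy)-2-hydroxypropyl]oxy}phenyl)-3-(tert-butyldimethylsilyloxy)-1-hydroxypropan-2-yl]oxy}benzonitrile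
Conditions: t-BuMe2SiCl (2.1 equiv), imidazole, CH2Cl2/DMF, −20 to 0 °C
Reagents that add atoms: tert-butylchlorodimethylsilane, CC(C)(C)[Si](C)(C)Cl
Why: The two unhindered primary hydroxyls should be silylated much faster than the two hindered secondary ones, which removes the seven-membered closure option from the key step (selective silyl ether formation).

**Step 10**
Reactants: 16 the bis(2-bromoaryl ether) diol
Product: 18 (2S,3S)-3-{(2R,3S)-2-[3,4-bis(triisopropylsilyloxy)phenyl]-3-[(tert-butyldimethylsilyloxy)methyl]-2,3-dihydro-1,4-benzodioxin-6-yl}-2-[(tert-butyldimethylsilyloxy)methyl]-2,3-dihydro-1,4-benzodioxine-6-carbonitrile, via mono-cyclised bromo alcohol 17 (not isolated)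
Conditions: Pd(OAc)2 (10 mol %), rac-2-(di-tert-butylphosphino)-1,1'-binaphthyl (12 mol %), Cs2CO3 (4 equiv), toluene (0.02 M), 80 °C
Reagents that add atoms: none
Why: Zerovalent palladium formed from Pd(OAc)2 and the bulky phosphine should insert into each aryl C–Br bond, Cs2CO3 turns the neighbouring secondary hydroxyl into a divalent-palladium alkoxide inside a seven-membered oxapalladacycle, and C–O reductive elimination then forges O(C7)–C5 of ring A (expected first, at the more electron-poor bromide) and O(C8')–C5 of ring B. The closest known reaction type is the intramolecular Buchwald–Hartwig etherification of 2-(2-bromoaryloxy) alcohols to 1,4-benzodioxanes, here run twice in one flask. Each dioxane ring closes in a 6-exo sense, the oxygen bonding to the ipso carbon while bromide leaves outside the new ring. No stereocentre is created: C7, C8, C7' and C8' keep their configurations because no bond to them is made or broken, so the threo half becomes trans ring 1 and the erythro half becomes cis ring 2. The step needs six-membered over seven-membered closure and reductive elimination over β-hydride elimination; the first is secured by the silylated primary hydroxyls and by each hydroxyl reaching only its own bromide, the second by the bulky electron-rich ligand.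

**Step 11**
Reactants: 18 the bis-benzodioxane nitrile
Product: 20 (2S,3S)-3-{(2R,3S)-2-[3,4-bis(triisopropylsilyloxy)phenyl]-3-[(tert-butyldimethylsilyloxy)methyl]-2,3-dihydro-1,4-benzodioxin-6-yl}-2-[(tert-butyldimethylsilyloxy)methyl]-2,3-dihydro-1,4-benzodioxine-6-carbaldehyde, via N-aluminio aldimine 19 (not isolated)
Conditions: i-Bu2AlH (1.3 equiv), CH2Cl2, −78 °C; then aqueous potassium sodium tartrate, 25 °C
Reagents that add atoms: water, O
Why: One hydride should add to the nitrile to give an aluminium aldiminate that is stable at −78 °C and is hydrolysed to the aldehyde on work-up (partial reduction of a nitrile).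

**Step 12**
Reactants: 20 the bis-benzodioxane aldehyde, 21 (triphenylphosphoranylidene)acetaldehyde
Product: 22 (E)-3-[(2S,3S)-3-{(2R,3S)-2-[3,4-bis(triisopropylsilyloxy)phenyl]-3-[(tert-butyldimethylsilyloxy)methyl]-2,3-dihydro-1,4-benzodioxin-6-yl}-2-[(tert-butyldimethylsilyloxy)methyl]-2,3-dihydro-1,4-benzodioxin-6-yl]prop-2-enal
Conditions: 21 (1.3 equiv), toluene, 80 °C
Reagents that add atoms: none
Why: The stabilised formyl ylide should give the E-enal, and holding the ylide near 1.3 equiv limits a second olefination of the product (Wittig olefination).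

**Step 13**
Reactants: 22 the silyl-protected enal
Product: 23 CNP0302404.1, (E)-3-{(2S,3S)-3-[(2R,3S)-2-(3,4-dihydroxyphenyl)-3-(hydroxymethyl)-2,3-dihydro-1,4-benzodioxin-6-yl]-2-(hydroxymethyl)-2,3-dihydro-1,4-benzodioxin-6-yl}prop-2-enal
Conditions: Bu4NF/AcOH (1:1, 6 equiv), THF, 0 to 25 °C
Reagents that add atoms: none
Why: Fluoride should cleave all four Si–O bonds, and the acetic acid buffer keeps the phenoxide level low so that neither the enal nor cis ring 2 (which could open through a para-quinone methide) is attacked (global desilylation).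

**Compound list**
1 | 4-bromobenzene-1,2-diol | Oc1ccc(Br)cc1O | starting material
2 | 4-bromo-1,2-bis(triisopropylsilyloxy)benzene | Brc1ccc(O[Si](C(C)C)(C(C)C)C(C)C)c(O[Si](C(C)C)(C(C)C)C(C)C)c1 | intermediate
3 | methyl (S)-2,2-dimethyl-1,3-dioxolane-4-carboxylate | COC(=O)[C@@H]1COC(C)(C)O1 | starting material
4 | 3,4-bis(triisopropylsilyloxy)phenyllithium | [Li]c1ccc(O[Si](C(C)C)(C(C)C)C(C)C)c(O[Si](C(C)C)(C(C)C)C(C)C)c1 | intermediate
5 | [3,4-bis(triisopropylsilyloxy)phenyl][(4S)-2,2-dimethyl-1,3-dioxolan-4-yl]methanone | O=C(c1ccc(O[Si](C(C)C)(C(C)C)C(C)C)c(O[Si](C(C)C)(C(C)C)C(C)C)c1)[C@@H]1COC(C)(C)O1 | intermediate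
6 | (R)-[3,4-bis(triisopropylsilyloxy)phenyl][(4S)-2,2-dimethyl-1,3-dioxolan-4-yl]methanol | O[C@H](c1ccc(O[Si](C(C)C)(C(C)C)C(C)C)c(O[Si](C(C)C)(C(C)C)C(C)C)c1)[C@@H]1COC(C)(C)O1 | intermediate
7 | 3-bromo-4-fluorobenzaldehyde | O=Cc1ccc(F)c(Br)c1 | starting material
8 | 3-bromo-4-{(R)-[3,4-bis(triisopropylsilyloxy)phenyl][(4S)-2,2-dimethyl-1,3-dioxolan-4-yl]methoxy}benzaldehyde | O=Cc1ccc(O[C@H](c2ccc(O[Si](C(C)C)(C(C)C)C(C)C)c(O[Si](C(C)C)(C(C)C)C(C)C)c2)[C@@H]2COC(C)(C)O2)c(Br)c1 | intermediate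
9 | 3-bromo-4-hydroxybenzonitrile | N#Cc1ccc(O)c(Br)c1 | starting material
10 | (R)-4-benzyl-3-(chloroacetyl)oxazolidin-2-one | O=C(CCl)N1[C@H](Cc2ccccc2)COC1=O | starting material
11 | (R)-4-benzyl-3-[(2-bromo-4-cyanophenoxy)acetyl]oxazolidin-2-one | N#Cc1ccc(OCC(=O)N2[C@H](Cc3ccccc3)COC2=O)c(Br)c1 | intermediate
12 | Z-dibutylboron enolate of 11 | N#Cc1ccc(O/C=C(\OB(CCCC)CCCC)N2[C@H](Cc3ccccc3)COC2=O)c(Br)c1 | intermediate
13 | (R)-4-benzyl-3-[(2R,3S)-2-(2-bromo-4-cyanophenoxy)-3-(3-bromo-4-{(R)-[3,4-bis(triisopropylsilyloxy)phenyl][(4S)-2,2-dimethyl-1,3-dioxolan-4-yl]methoxy}phenyl)-3-hydroxypropanoyl]oxazolidin-2-one | N#Cc1ccc(O[C@@H](C(=O)N2[C@H](Cc3ccccc3)COC2=O)[C@@H](O)c2ccc(O[C@H](c3ccc(O[Si](C(C)C)(C(C)C)C(C)C)c(O[Si](C(C)C)(C(C)C)C(C)C)c3)[C@@H]3COC(C)(C)O3)c(Br)c2)c(Br)c1 | intermediate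
14 | 3-bromo-4-{[(1S,2S)-1-(3-bromo-4-{(R)-[3,4-bis(triisopropylsilyloxy)phenyl][(4S)-2,2-dimethyl-1,3-dioxolan-4-yl]methoxy}phenyl)-1,3-dihydroxypropan-2-yl]oxy}benzonitrile | N#Cc1ccc(O[C@@H](CO)[C@@H](O)c2ccc(O[C@H](c3ccc(O[Si](C(C)C)(C(C)C)C(C)C)c(O[Si](C(C)C)(C(C)C)C(C)C)c3)[C@@H]3COC(C)(C)O3)c(Br)c2)c(Br)c1 | intermediate
15 | 3-bromo-4-{[(1S,2S)-1-(3-bromo-4-{[(1R,2S)-1-[3,4-bis(triisopropylsilyloxy)phenyl]-2,3-dihydroxypropyl]oxy}phenyl)-1,3-dihydroxypropan-2-yl]oxy}benzonitrile | N#Cc1ccc(O[C@@H](CO)[C@@H](O)c2ccc(O[C@H](c3ccc(O[Si](C(C)C)(C(C)C)C(C)C)c(O[Si](C(C)C)(C(C)C)C(C)C)c3)[C@@H](O)CO)c(Br)c2)c(Br)c1 | intermediate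
16 | 3-bromo-4-{[(1S,2S)-1-(3-bromo-4-{[(1R,2S)-1-[3,4-bis(triisopropylsilyloxy)phenyl]-3-(tert-butyldimethylsilyloxy)-2-hydroxypropyl]oxy}phenyl)-3-(tert-butyldimethylsilyloxy)-1-hydroxypropan-2-yl]oxy}benzonitrile | N#Cc1ccc(O[C@@H](CO[Si](C)(C)C(C)(C)C)[C@@H](O)c2ccc(O[C@H](c3ccc(O[Si](C(C)C)(C(C)C)C(C)C)c(O[Si](C(C)C)(C(C)C)C(C)C)c3)[C@@H](O)CO[Si](C)(C)C(C)(C)C)c(Br)c2)c(Br)c1 | intermediate
17 | (2S,3S)-3-(3-bromo-4-{[(1R,2S)-1-[3,4-bis(triisopropylsilyloxy)phenyl]-3-(tert-butyldimethylsilyloxy)-2-hydroxypropyl]oxy}phenyl)-2-[(tert-butyldimethylsilyloxy)methyl]-2,3-dihydro-1,4-benzodioxine-6-carbonitrile | N#Cc1ccc2c(c1)O[C@@H](c1ccc(O[C@H](c3ccc(O[Si](C(C)C)(C(C)C)C(C)C)c(O[Si](C(C)C)(C(C)C)C(C)C)c3)[C@@H](O)CO[Si](C)(C)C(C)(C)C)c(Br)c1)[C@H](CO[Si](C)(C)C(C)(C)C)O2 | intermediate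
18 | (2S,3S)-3-{(2R,3S)-2-[3,4-bis(triisopropylsilyloxy)phenyl]-3-[(tert-butyldimethylsilyloxy)methyl]-2,3-dihydro-1,4-benzodioxin-6-yl}-2-[(tert-butyldimethylsilyloxy)methyl]-2,3-dihydro-1,4-benzodioxine-6-carbonitrile | N#Cc1ccc2c(c1)O[C@@H](c1ccc3c(c1)O[C@@H](CO[Si](C)(C)C(C)(C)C)[C@@H](c1ccc(O[Si](C(C)C)(C(C)C)C(C)C)c(O[Si](C(C)C)(C(C)C)C(C)C)c1)O3)[C@H](CO[Si](C)(C)C(C)(C)C)O2 | intermediate
19 | N-(diisobutylaluminio) aldimine of 18 | CC(C)C[Al](CC(C)C)N=Cc1ccc2c(c1)O[C@@H](c1ccc3c(c1)O[C@@H](CO[Si](C)(C)C(C)(C)C)[C@@H](c1ccc(O[Si](C(C)C)(C(C)C)C(C)C)c(O[Si](C(C)C)(C(C)C)C(C)C)c1)O3)[C@H](CO[Si](C)(C)C(C)(C)C)O2 | intermediate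
20 | (2S,3S)-3-{(2R,3S)-2-[3,4-bis(triisopropylsilyloxy)phenyl]-3-[(tert-butyldimethylsilyloxy)methyl]-2,3-dihydro-1,4-benzodioxin-6-yl}-2-[(tert-butyldimethylsilyloxy)methyl]-2,3-dihydro-1,4-benzodioxine-6-carbaldehyde | O=Cc1ccc2c(c1)O[C@@H](c1ccc3c(c1)O[C@@H](CO[Si](C)(C)C(C)(C)C)[C@@H](c1ccc(O[Si](C(C)C)(C(C)C)C(C)C)c(O[Si](C(C)C)(C(C)C)C(C)C)c1)O3)[C@H](CO[Si](C)(C)C(C)(C)C)O2 | intermediate
21 | (triphenylphosphoranylidene)acetaldehyde | O=CC=P(c1ccccc1)(c1ccccc1)c1ccccc1 | starting material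
22 | (E)-3-[(2S,3S)-3-{(2R,3S)-2-[3,4-bis(triisopropylsilyloxy)phenyl]-3-[(tert-butyldimethylsilyloxy)methyl]-2,3-dihydro-1,4-benzodioxin-6-yl}-2-[(tert-butyldimethylsilyloxy)methyl]-2,3-dihydro-1,4-benzodioxin-6-yl]prop-2-enal | O=C/C=C/c1ccc2c(c1)O[C@@H](c1ccc3c(c1)O[C@@H](CO[Si](C)(C)C(C)(C)C)[C@@H](c1ccc(O[Si](C(C)C)(C(C)C)C(C)C)c(O[Si](C(C)C)(C(C)C)C(C)C)c1)O3)[C@H](CO[Si](C)(C)C(C)(C)C)O2 | intermediate
23 | CNP0302404.1, (E)-3-{(2S,3S)-3-[(2R,3S)-2-(3,4-dihydroxyphenyl)-3-(hydroxymethyl)-2,3-dihydro-1,4-benzodioxin-6-yl]-2-(hydroxymethyl)-2,3-dihydro-1,4-benzodioxin-6-yl}prop-2-enal | O=C/C=C/c1ccc2c(c1)O[C@@H](c1ccc3c(c1)O[C@@H](CO)[C@@H](c1ccc(O)c(O)c1)O3)[C@H](CO)O2 | target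

**Count**
Total steps: 13. Longest linear sequence: 12 (steps 1–4 and 6–13; step 5 is a one-step side branch).

**Steps most likely to fail**

Step 10. β-Hydride elimination from the divalent-palladium alkoxide at the benzylic C7 oxygen (ketone formation with hydrodebromination) may compete, or the second closure at the hindered C8' hydroxyl may stall. The fallback sets out from 16 and replaces the aryl bromide/palladium manifold by oxidative copper coupling of aryl boron groups. Miyaura borylation of both bromides (PdCl2(dppf), bis(pinacolato)diboron, KOAc, dioxane, 85 °C) should give the bis(pinacol boronate) analogue of 16 F1. A double Chan–Lam etherification (Cu(OAc)2, 4-(dimethylamino)pyridine, 4 Å molecular sieves, O2, CH2Cl2, 25 °C) should then close both dioxane rings at the same two aryl–oxygen bonds, and the route is rejoined at 18.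

Step 4. Hydride transfer from the benzylic potassium alkoxide to the aryl aldehyde (Oppenauer/Tishchenko-type redox), or reversible alkoxide addition to the formyl group, may outrun the substitution at the hindered carbinol. The fallback sets out from 6 and uses an electrophile without a carbonyl. SNAr on 3-bromo-4-fluorobenzonitrile (KN(SiMe3)2, THF, −40 to 0 °C) should give 3-bromo-4-{(R)-[3,4-bis(triisopropylsilyloxy)phenyl][(4S)-2,2-dimethyl-1,3-dioxolan-4-yl]methoxy}benzonitrile F2. Partial reduction with i-Bu2AlH (toluene, −78 °C, aqueous tartrate work-up) then returns the aldehyde, and the route is rejoined at 8.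

Step 2. A second addition of the aryllithium to the ketone as it is released (tertiary alcohol), or base-induced epimerisation at C8' of the ketone, may erode the acylation. The fallback sets out from 2 (through aryllithium 4) and forms the C–C bond at the aldehyde oxidation level. Addition of 4 to (S)-2,2-dimethyl-1,3-dioxolane-4-carbaldehyde (THF, −78 °C) should give [3,4-bis(triisopropylsilyloxy)phenyl][(4S)-2,2-dimethyl-1,3-dioxolan-4-yl]methanol as a mixture of carbinol epimers F3. Oxidation with Dess–Martin periodinane (NaHCO3, CH2Cl2, 0 to 25 °C) then gives the ketone, and the route is rejoined at 5, after which step 3 resets C7'.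

**Further compounds**
F1 | step 10 | bis(pinacol boronate) analogue of 16 (both Br replaced by 4,4,5,5-tetramethyl-1,3,2-dioxaborolan-2-yl) | N#Cc1ccc(O[C@@H](CO[Si](C)(C)C(C)(C)C)[C@@H](O)c2ccc(O[C@H](c3ccc(O[Si](C(C)C)(C(C)C)C(C)C)c(O[Si](C(C)C)(C(C)C)C(C)C)c3)[C@@H](O)CO[Si](C)(C)C(C)(C)C)c(B4OC(C)(C)C(C)(C)O4)c2)c(B5OC(C)(C)C(C)(C)O5)c1
F2 | step 4 | 3-bromo-4-{(R)-[3,4-bis(triisopropylsilyloxy)phenyl][(4S)-2,2-dimethyl-1,3-dioxolan-4-yl]methoxy}benzonitrile | N#Cc1ccc(O[C@H](c2ccc(O[Si](C(C)C)(C(C)C)C(C)C)c(O[Si](C(C)C)(C(C)C)C(C)C)c2)[C@@H]2COC(C)(C)O2)c(Br)c1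
F3 | step 2 | [3,4-bis(triisopropylsilyloxy)phenyl][(4S)-2,2-dimethyl-1,3-dioxolan-4-yl]methanol, mixture of carbinol epimers | OC(c1ccc(O[Si](C(C)C)(C(C)C)C(C)C)c(O[Si](C(C)C)(C(C)C)C(C)C)c1)[C@@H]1COC(C)(C)O1
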